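At 20 s, the time of reading in both flasks, I want to know where each mole of substrate, the limiting reagent, stands.

- north-west: substrate 10 mM; reagent 2.40 equiv; free catalyst 0.5 mol%; time 20 s
- west: substrate 10 mM; reagent 1.20 equiv; free catalyst 0.5 mol%; time 20 s

    target + free catalyst ⇌ isomer of the product + free catalyst, rate k1*[free catalyst]*[target] forward; the back reaction follows from the equilibrium constant (k1 = 670 M⁻¹ s⁻¹)
    substrate + reagent ⇌ isomer of the product (K2 = 26000 M⁻¹, k2 = 0.083 M⁻¹ s⁻¹)
    substrate + reagent → uncatalysed product (k3 = 0.073 M⁻¹ s⁻¹)
    substrate + reagent ⇌ target (K4 = 240 M⁻¹, k4 = 5.9 M⁻¹ s⁻¹)
    2 free catalyst → spent catalyst (k5 = 71 M⁻¹ s⁻¹)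

- where a step has two of a species, its rate is k times that concentration squared, and two are used at each turn
- run time (north-west): 20 s

- which of these there is most of at the end, counted by the substrate in it, north-west (substrate / uncatalysed product / isomer of the product / target)
- which of these there is most of at the end, counted by the substrate in it, west (substrate / uncatalysed product / isomer of the product / target)
- amount of the one of these that there is most of at the end, in percent of the substrate charged, north-west
- amount of the one of these that there is most of at the end, in percent of the substrate charged, west

Each route uses one reagent per substrate, so c(reagent) minus c(substrate) holds at 14.0 mM in north-west and 2.00 mM in west. Free catalyst, charged at 0.0500 mM, stands at 0.0467 mM at mid-run. Per unit of target, target goes on to isomer of the product at 0.0313 s⁻¹ and back to substrate and reagent at 0.0246 s⁻¹.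

Now I divide the making of target by its loss and set the quotient to one, as in a steady-state treatment, so time drops out. The standing ratio is 106 M⁻¹, the value of c(target)/(c(substrate)·c(reagent)) at which target is made as fast as it leaves. Target per substrate is then this ratio times c(reagent).

I let isomer of the product collect 0.626 per target over the run, as an estimate. I drop the direct routes, because the step to target has the larger rate constant. With 172 M⁻¹ as the ratio times target plus its isomer, closing the books is one quadratic per flask. My books put reagent at 16.6 mM in north-west and 6.66 mM in west at the end, so I estimate target per substrate at 1.76 and 0.706.

| Ledger, % of substrate charged | north-west | west |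
|---|---|---|
| substrate | 26.0% | 46.6% |
| target | 45.5% | 32.8% |
| isomer of the product | 28.5% | 20.5% |

I commit to target in north-west and substrate in west.

The forecast, by another route (“Each run was hand-stepped in 5 s blocks”), says target at 49.4% (47.5% to 51.5%) in north-west and substrate at 45.9% (44% to 48%) in west. Its north-west target is higher than mine.

The flask gives target at 49.5% in north-west and substrate at 45.8% in west, so the forecast stands within its margins.

In west, target is made 4.46 times as fast as it is used at 5.29 s, each step taken net, and 0.886 times as fast at 20.0 s. The readings give 0.770 target per substrate in west and 2.36 in north-west.

Take west with 2.00 equiv of reagent: the excess is 10.0 mM, I put reagent at 13.1 mM at the end, and the standing ratio gives 1.39 target per substrate, so I expect target to lead at 42.6%. That flask gives target at 46.4%, with substrate at 27.0%.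

The constants are made up.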